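Slowness is what you should watch in this run, so here is a quick number for it.

| flask | electrophile | free base | protonated nucleophile | protic impurity | scavenger | remark | time |
|---|---|---|---|---|---|---|---|
| larch | 0.14 M | 0.22 M | 0.14 M | 0.14 M | 0.14 M | run made earlier |  |
| birch | 0.14 M | 0.50 M | 0.14 M | 0.14 M | 0.14 M | run made earlier |  |
| flask | 0.14 M |  | 0.140 M | 0.140 M | 0.140 M |  | 2.0 h |

| run | time / min | product / % | electrophile / % |
|---|---|---|---|
| larch | 10.0 | 20.8 | 79.7 |
| larch | 20.0 | 36.3 | 63.6 |
| larch | 50.0 | 58.4 | 41.6 |
| larch | 120 | 75.7 | 24.1 |
| birch | 10.0 | 22.5 | 77.5 |
| birch | 20.0 | 39.1 | 61.3 |
| birch | 50.0 | 63.6 | 36.7 |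
| birch | 120 | 81.6 | 18.2 |

(readings scatter by 0.3 percentage points)

- the concentration of free base at which the part of the electrophile that has reacted at 2.0 h is just 80%, in M

- what is said of acid set free includes idle adduct
- the amount of free base is what is sought; it is there from the start
- the numbers in the tables scatter by 0.3 percentage points (one standard deviation)
- steps thought possible: nucleophile + acid set free <-> protonated nucleophile; nucleophile + acid set free <-> idle adduct; protic impurity + free base -> quenched reagent; acid set free + free base <-> salt of the base; electrophile + nucleophile -> acid set free + product; acid set free + scavenger -> scavenged by-product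

Electrophile and protonated nucleophile are charged at 0.14 M each, so I treat the reaction as second-order between equal partners. The part reacted is then time over time plus a slowness, the usual second-order half-life. Slowness is the time at which the electrophile used equals the electrophile left. For the wanted part at 2.0 h, it must be the time multiplied by the part left over the part used, 30.0 min.

The larch run reads 39.3 min at 10.0 min, 34.9 min at 20.0 min, 35.6 min at 50.0 min and 38.1 min at 120 min, so it dips and recovers and is not a constant there; I compare the last reading, which stands at the time you asked about. The birch run drifts from 34.4 min to 26.7 min. The required slowness is shorter than larch's and longer than birch's. Taking the inverse of slowness as a straight line in free base charged, my own reckoning gives 0.397 M.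

Your hunch, the forecast, is lower: 0.37 M, between 0.3 M and 0.44 M, on the ground that "the response should saturate above about 0.28 M".

    nucleophile + acid set free ⇌ protonated nucleophile, settled at all times (K = 110 /M)
    nucleophile + acid set free ⇌ idle adduct, settled at all times (K = 240 /M)
    protic impurity + free base → quenched reagent (k = 0.280 /M/min)
    acid set free + free base ⇌ salt of the base (K = 7.50 × 10⁵ /M, k = 7.20 /M/min)
    electrophile + nucleophile → acid set free + product (k = 0.300 /M/min)
    acid set free + scavenger → scavenged by-product (k = 76.0 /M/min)

The flask needs 0.332 M of free base, which is 0.0380 M below the forecast and inside its range, so the forecast held. In this flask, 25.7% of the charged free base is still free at 2.00 h. Now hold the slowness at 30.0 min and compare it with this flask. At 0.200 h the rule gives 28.6% and the flask has used 25.3%. At 1.00 h the rule gives 66.7% against 65.6%. At 6.00 h the rule gives 92.3%, and the flask has used 93.1%.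

The runs stem from a simulated flask on assumed constants, noise included.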